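**Retrosynthetic overview**
- The route rests on the C2=C3 unit of ring C: C2 carries ring B, C3 carries an oxygen, and O1–C2 joins it to C8a of ring A. This unit maps onto an aryl alkyne that is closed onto the C8a oxygen by an electrophile that stays on C3.
- Endgame: the 4'-O–prenyl bond is made by Mitsunobu reaction on a 7-O-silyl phenol, the O-benzyl ethers are removed by hydrogenolysis, and C3–OMe comes from C3–I by copper-catalysed methoxylation.
- Key disconnection: O1–C2 and C3–I, by iodocyclisation of a 1-(2-hydroxyaryl)-3-arylpropynone. Ring C is the only ring formed; rings A and B are bought.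
- Ynone: the C4–C3 bond comes from a lithium arylacetylide (from O-benzylvanillin by Ohira–Bestmann homologation) and a salicylaldehyde, followed by MnO2 oxidation.
- Salicylaldehyde: from 2,4,6-trihydroxybenzaldehyde by dibenzylation, MOM protection, Baeyer–Villiger oxidation and O-methylation (this oxygen becomes the C8 methoxy group), MOM removal and ortho-formylation.

Key step: step 10

Remark: alcohol 13 is formed as a racemate; its only stereocentre is removed in step 9, and the target has none.

**Route**

Step 1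
Reactants: 1 2,4,6-trihydroxybenzaldehyde; 2 benzyl bromide (first equivalent)
Product: 3 2,4-bis(benzyloxy)-6-hydroxybenzaldehyde
Conditions: BnBr (2.05 equiv in all), K2CO3 (2.1 equiv), DMF, 0 °C to rt
Reagents that add atoms: benzyl bromide (second equivalent of 2), BrCc1ccccc1
Why: Twofold Williamson etherification, in which the first equivalent of benzyl bromide takes the unchelated para hydroxyl and the second takes one ortho hydroxyl, while the last ortho hydroxyl is held in a hydrogen bond to the aldehyde and should stay free under these mild conditions.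

Step 2
Reactants: 3 2,4-bis(benzyloxy)-6-hydroxybenzaldehyde
Product: 4 2,4-bis(benzyloxy)-6-(methoxymethoxy)benzaldehyde
Conditions: MOMCl, i-Pr2NEt, CH2Cl2, 0 °C to reflux
Reagents that add atoms: chloromethyl methyl ether (MOMCl), COCCl
Why: O-alkylation of the chelated phenol with the reactive α-chloro ether gives an acetal that is orthogonal to the benzyl ethers and to the methyl ether installed in step 4.

Step 3
Reactants: 4 2,4-bis(benzyloxy)-6-(methoxymethoxy)benzaldehyde
Product: 6 2,4-bis(benzyloxy)-6-(methoxymethoxy)phenol, via aryl formate 5 (not isolated)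
Conditions: mCPBA, CH2Cl2, 0 °C to rt; then K2CO3 (cat.), MeOH, rt
Reagents that add atoms: 3-chloroperoxybenzoic acid (mCPBA), OOC(=O)c1cccc(Cl)c1
Why: In the Baeyer–Villiger (Dakin-type) oxidation of this 2,4,6-trialkoxybenzaldehyde the electron-rich aryl group migrates to oxygen, and methanolysis of the formate frees the phenol.

Step 4
Reactants: 6 2,4-bis(benzyloxy)-6-(methoxymethoxy)phenol
Product: 7 1,5-bis(benzyloxy)-2-methoxy-3-(methoxymethoxy)benzene
Conditions: MeI, K2CO3, acetone, reflux
Reagents that add atoms: iodomethane, CI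
Why: Williamson methylation of the only free phenol fixes the methoxy group that becomes the C8 substituent.

Step 5
Reactants: 7 1,5-bis(benzyloxy)-2-methoxy-3-(methoxymethoxy)benzene
Product: 8 3,5-bis(benzyloxy)-2-methoxyphenol
Conditions: HCl (cat.), MeOH, 50 °C
Reagents that add atoms: none
Why: Acid-catalysed acetal exchange with methanol removes the MOM group as dimethoxymethane and leaves the benzyl and methyl ethers untouched.

Step 6
Reactants: 8 3,5-bis(benzyloxy)-2-methoxyphenol
Product: 9 4,6-bis(benzyloxy)-2-hydroxy-3-methoxybenzaldehyde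
Conditions: (CH2O)n, MgCl2, Et3N, MeCN, reflux; aq. HCl work-up
Reagents that add atoms: paraformaldehyde (reacts as formaldehyde), C=O
Why: In the Casnati–Skattebøl ortho-formylation the magnesium phenoxide delivers formaldehyde to the single free ortho position, and the benzylic alkoxide is oxidised to the aldehyde by hydride transfer to a second formaldehyde, so the para C–H is not touched.

Step 7
Reactants: 10 4-benzyloxy-3-methoxybenzaldehyde
Product: 11 1-(benzyloxy)-4-ethynyl-2-methoxybenzene
Conditions: dimethyl (1-diazo-2-oxopropyl)phosphonate, K2CO3, MeOH, rt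
Reagents that add atoms: dimethyl (1-diazo-2-oxopropyl)phosphonate, CC(=O)C(=[N+]=[N-])P(=O)(OC)OC
Why: In the Seyferth–Gilbert homologation (Ohira–Bestmann variant) methoxide releases the diazomethylphosphonate anion, which olefinates the aldehyde, and loss of N2 with 1,2-hydrogen shift gives the terminal alkyne.

Step 8
Reactants: 11 1-(benzyloxy)-4-ethynyl-2-methoxybenzene (2.4 equiv); 9 4,6-bis(benzyloxy)-2-hydroxy-3-methoxybenzaldehyde
Product: 13 1-[4,6-bis(benzyloxy)-2-hydroxy-3-methoxyphenyl]-3-(4-benzyloxy-3-methoxyphenyl)prop-2-yn-1-ol (racemic), via lithium acetylide 12 (not isolated)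
Conditions: n-BuLi (2.3 equiv), THF, −78 °C; then 9, −78 °C to 0 °C; aq. NH4Cl; crude product used at once
Reagents that add atoms: none
Why: One equivalent of the acetylide deprotonates the phenol and a second adds to the lithium-chelated aldehyde (1,2-addition of a lithium acetylide), giving the carbinol centre without control as a racemate that step 9 erases.

Step 9
Reactants: 13 1-[4,6-bis(benzyloxy)-2-hydroxy-3-methoxyphenyl]-3-(4-benzyloxy-3-methoxyphenyl)prop-2-yn-1-ol
Product: 14 1-[4,6-bis(benzyloxy)-2-hydroxy-3-methoxyphenyl]-3-(4-benzyloxy-3-methoxyphenyl)prop-2-yn-1-one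
Conditions: MnO2 (activated, excess), CH2Cl2, rt
Reagents that add atoms: none
Why: MnO2 oxidises the doubly activated (benzylic and propargylic) alcohol selectively under neutral conditions, and the resulting ynone is stabilised by the hydrogen bond from the ortho phenol.

Step 10
Reactants: 14 1-[4,6-bis(benzyloxy)-2-hydroxy-3-methoxyphenyl]-3-(4-benzyloxy-3-methoxyphenyl)prop-2-yn-1-one
Product: 15 5,7-bis(benzyloxy)-2-(4-benzyloxy-3-methoxyphenyl)-3-iodo-8-methoxychromen-4-one
Conditions: I2 (1.5 equiv), NaHCO3 (2 equiv), MeCN, 0 °C to rt, dark; aq. Na2S2O3 work-up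
Reagents that add atoms: iodine, II
Why: Iodine forms an iodonium ion on the triple bond whose positive charge sits on the alkyne carbon bonded to the 4-benzyloxy-3-methoxyphenyl group; the phenol oxygen (the future O1) attacks that carbon anti to iodine and NaHCO3 takes up the proton, so O1–C2 and C3–I form in one operation. The closest known reaction is the iodine- or ICl-induced electrophilic cyclisation of 2-alkoxyaryl and 2-hydroxyaryl ynones to 3-iodochromones. Ring C closes in the 6-endo-dig mode, and no stereocentre is formed. The step needs 6-endo closure over 5-exo closure (aurone) and alkyne activation over iodination of the ring A C–H para to the phenol. The first is secured by the electron-rich aryl group, which stabilises charge at the distal alkyne carbon, together with the polarisation of the ynone. The second is secured by the carbonyl-chelated, poorly ionised phenol under heterogeneous NaHCO3, by a mild iodine source used in small excess at low temperature, and by the fact that ring A is no longer a phenol once ring C has closed.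

Step 11
Reactants: 15 5,7-bis(benzyloxy)-2-(4-benzyloxy-3-methoxyphenyl)-3-iodo-8-methoxychromen-4-one
Product: 16 5,7-bis(benzyloxy)-2-(4-benzyloxy-3-methoxyphenyl)-3,8-dimethoxychromen-4-one
Conditions: NaOMe (3 equiv), CuI (20 mol %), 1,10-phenanthroline (40 mol %), MeOH/toluene, 100 °C, sealed tube
Reagents that add atoms: sodium methoxide, [Na+].[O-]C
Why: Ullmann-type copper-catalysed C–O coupling replaces the C3 iodide of the iodo-enone by methoxide, and the benzyl and methyl ethers are inert to the alkoxide.

Step 12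
Reactants: 16 5,7-bis(benzyloxy)-2-(4-benzyloxy-3-methoxyphenyl)-3,8-dimethoxychromen-4-one
Product: 17 5,7-dihydroxy-2-(4-hydroxy-3-methoxyphenyl)-3,8-dimethoxychromen-4-one
Conditions: H2 (1 atm), 10% Pd/C, THF/MeOH, rt
Reagents that add atoms: none
Why: Palladium-catalysed hydrogenolysis cleaves the three benzylic C–O bonds, while the tetrasubstituted C2=C3 double bond of the flavone and the methyl ethers should not be reduced at one atmosphere.

Step 13
Reactants: 17 5,7-dihydroxy-2-(4-hydroxy-3-methoxyphenyl)-3,8-dimethoxychromen-4-one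
Product: 18 7-[tert-butyl(dimethyl)silyl]oxy-5-hydroxy-2-(4-hydroxy-3-methoxyphenyl)-3,8-dimethoxychromen-4-one
Conditions: TBSCl (1.05 equiv), imidazole (2.2 equiv), DMF, 0 °C
Reagents that add atoms: tert-butyl(chloro)dimethylsilane (TBSCl), CC(C)(C)[Si](C)(C)Cl
Why: Base-mediated silylation should take the most acidic hydroxyl, the 7-OH para to the pyranone carbonyl, because the 5-OH is locked in a hydrogen bond to C4=O and the 4'-OH is the weaker acid; any bis-silyl ether can be recycled to 17 by desilylation.

Step 14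
Reactants: 18 7-[tert-butyl(dimethyl)silyl]oxy-5-hydroxy-2-(4-hydroxy-3-methoxyphenyl)-3,8-dimethoxychromen-4-one; 19 3-methylbut-2-en-1-ol (prenol)
Product: 20 7-[tert-butyl(dimethyl)silyl]oxy-5-hydroxy-3,8-dimethoxy-2-[3-methoxy-4-(3-methylbut-2-enyloxy)phenyl]chromen-4-one
Conditions: PPh3, DIAD, THF, 0 °C to rt
Reagents that add atoms: none
Why: Mitsunobu etherification alkylates the 4'-phenol with the primary allylic alcohol under neutral conditions that keep the aryl silyl ether in place, and the chelated 5-OH does not react.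

Step 15
Reactants: 20 7-[tert-butyl(dimethyl)silyl]oxy-5-hydroxy-3,8-dimethoxy-2-[3-methoxy-4-(3-methylbut-2-enyloxy)phenyl]chromen-4-one
Product: 21 5,7-dihydroxy-3,8,3'-trimethoxy-4'-prenyloxyflavone (target)
Conditions: TBAF, AcOH, THF, 0 °C
Reagents that add atoms: none
Why: Fluoride cleaves the Si–O bond of the aryl silyl ether, and the acetic acid buffer keeps the prenyl ether and the flavone away from strongly basic phenoxide conditions.

**Compound list**
1 | 2,4,6-trihydroxybenzaldehyde | O=Cc1c(O)cc(O)cc1O | starting material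
2 | benzyl bromide | BrCc1ccccc1 | starting material
3 | 2,4-bis(benzyloxy)-6-hydroxybenzaldehyde | O=Cc1c(O)cc(OCc2ccccc2)cc1OCc1ccccc1 | intermediate
4 | 2,4-bis(benzyloxy)-6-(methoxymethoxy)benzaldehyde | O=Cc1c(OCOC)cc(OCc2ccccc2)cc1OCc1ccccc1 | intermediate
5 | 2,4-bis(benzyloxy)-6-(methoxymethoxy)phenyl formate | O=COc1c(OCOC)cc(OCc2ccccc2)cc1OCc1ccccc1 | intermediate
6 | 2,4-bis(benzyloxy)-6-(methoxymethoxy)phenol | Oc1c(OCOC)cc(OCc2ccccc2)cc1OCc1ccccc1 | intermediate
7 | 1,5-bis(benzyloxy)-2-methoxy-3-(methoxymethoxy)benzene | COc1c(OCOC)cc(OCc2ccccc2)cc1OCc1ccccc1 | intermediate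
8 | 3,5-bis(benzyloxy)-2-methoxyphenol | COc1c(O)cc(OCc2ccccc2)cc1OCc1ccccc1 | intermediate
9 | 4,6-bis(benzyloxy)-2-hydroxy-3-methoxybenzaldehyde | O=Cc1c(O)c(OC)c(OCc2ccccc2)cc1OCc1ccccc1 | intermediate
10 | 4-benzyloxy-3-methoxybenzaldehyde | COc1cc(C=O)ccc1OCc1ccccc1 | starting material
11 | 1-(benzyloxy)-4-ethynyl-2-methoxybenzene | C#Cc1ccc(OCc2ccccc2)c(OC)c1 | intermediate
12 | [(4-benzyloxy-3-methoxyphenyl)ethynyl]lithium | [Li]C#Cc1ccc(OCc2ccccc2)c(OC)c1 | intermediate
13 | 1-[4,6-bis(benzyloxy)-2-hydroxy-3-methoxyphenyl]-3-(4-benzyloxy-3-methoxyphenyl)prop-2-yn-1-ol (racemic) | OC(C#Cc1ccc(OCc2ccccc2)c(OC)c1)c1c(O)c(OC)c(OCc2ccccc2)cc1OCc1ccccc1 | intermediate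
14 | 1-[4,6-bis(benzyloxy)-2-hydroxy-3-methoxyphenyl]-3-(4-benzyloxy-3-methoxyphenyl)prop-2-yn-1-one | O=C(C#Cc1ccc(OCc2ccccc2)c(OC)c1)c1c(O)c(OC)c(OCc2ccccc2)cc1OCc1ccccc1 | intermediate
15 | 5,7-bis(benzyloxy)-2-(4-benzyloxy-3-methoxyphenyl)-3-iodo-8-methoxychromen-4-one | O=c1c(I)c(-c2ccc(OCc3ccccc3)c(OC)c2)oc2c(OC)c(OCc3ccccc3)cc(OCc3ccccc3)c12 | intermediate
16 | 5,7-bis(benzyloxy)-2-(4-benzyloxy-3-methoxyphenyl)-3,8-dimethoxychromen-4-one | COc1c(-c2ccc(OCc3ccccc3)c(OC)c2)oc2c(OC)c(OCc3ccccc3)cc(OCc3ccccc3)c2c1=O | intermediate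
17 | 5,7-dihydroxy-2-(4-hydroxy-3-methoxyphenyl)-3,8-dimethoxychromen-4-one | COc1cc(-c2oc3c(OC)c(O)cc(O)c3c(=O)c2OC)ccc1O | intermediate
18 | 7-[tert-butyl(dimethyl)silyl]oxy-5-hydroxy-2-(4-hydroxy-3-methoxyphenyl)-3,8-dimethoxychromen-4-one | COc1cc(-c2oc3c(OC)c(O[Si](C)(C)C(C)(C)C)cc(O)c3c(=O)c2OC)ccc1O | intermediate
19 | 3-methylbut-2-en-1-ol (prenol) | CC(C)=CCO | starting material
20 | 7-[tert-butyl(dimethyl)silyl]oxy-5-hydroxy-3,8-dimethoxy-2-[3-methoxy-4-(3-methylbut-2-enyloxy)phenyl]chromen-4-one | COc1cc(-c2oc3c(OC)c(O[Si](C)(C)C(C)(C)C)cc(O)c3c(=O)c2OC)ccc1OCC=C(C)C | intermediate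
21 | 5,7-dihydroxy-3,8,3'-trimethoxy-4'-prenyloxyflavone | COc1cc(-c2oc3c(OC)c(O)cc(O)c3c(=O)c2OC)ccc1OCC=C(C)C | target

**Step count**
Total: 15 steps. Longest linear sequence: 14 steps (steps 1–6 and 8–15); step 7 is a one-step side branch.

**Steps most likely to fail**

1. Step 10 (iodocyclisation). It may fail through electrophilic iodination of ring A at the C–H para to the free phenol before the ring closes, through base-triggered oxa-Michael closure that ends in protonation instead of iodination, or through 5-exo closure. The fallback separates ring closure from C–I bond formation and sets out from 14. Treatment with Et2NH in EtOH at 60 °C (amine conjugate addition to the ynone, then addition–elimination by the phenol, 6-endo) should give 5,7-bis(benzyloxy)-2-(4-benzyloxy-3-methoxyphenyl)-8-methoxychromen-4-one F1. Deprotonation at C3 with LiN(i-Pr)2 in THF at −78 °C should give [5,7-bis(benzyloxy)-2-(4-benzyloxy-3-methoxyphenyl)-8-methoxy-4-oxochromen-3-yl]lithium F2, and quenching with I2 returns to the route at 15.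

2. Step 11 (copper-catalysed methoxylation). It may fail through reductive loss of iodine, or through methoxide addition at C2 with opening of the pyranone ring. The fallback sets out from 15 and replaces C–O coupling by borylation and oxidation. Miyaura borylation (PdCl2(dppf), bis(pinacolato)diboron, KOAc, dioxane, 80 °C) should give 5,7-bis(benzyloxy)-2-(4-benzyloxy-3-methoxyphenyl)-8-methoxy-3-(4,4,5,5-tetramethyl-1,3,2-dioxaborolan-2-yl)chromen-4-one F3. Oxidation with NaBO3·4H2O in THF/H2O should give 5,7-bis(benzyloxy)-2-(4-benzyloxy-3-methoxyphenyl)-3-hydroxy-8-methoxychromen-4-one F4. Methylation of the flavonol hydroxyl with MeI and K2CO3 in acetone returns to the route at 16.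

3. Step 13 (selective 7-O-silylation). It may fail through poor discrimination between the 7-OH and the 4'-OH, giving bis-silylation or silylation at O4'. The fallback sets out from 17, uses no protecting group and relies on the opposite selectivity. KOt-Bu (2.1 equiv) in DMF at 0 °C should give dipotassium 5-hydroxy-3,8-dimethoxy-2-(3-methoxy-4-oxidophenyl)-4-oxochromen-7-olate F5. In this dianion the less stabilised 4'-phenoxide is the stronger nucleophile, so 1-bromo-3-methylbut-2-ene (1.0 equiv) should alkylate O4' and, after work-up with aqueous HCl, return to the route at 21.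

**Further compounds**
F1 | step 10 | 5,7-bis(benzyloxy)-2-(4-benzyloxy-3-methoxyphenyl)-8-methoxychromen-4-one | O=c1cc(-c2ccc(OCc3ccccc3)c(OC)c2)oc2c(OC)c(OCc3ccccc3)cc(OCc3ccccc3)c12
F2 | step 10 | [5,7-bis(benzyloxy)-2-(4-benzyloxy-3-methoxyphenyl)-8-methoxy-4-oxochromen-3-yl]lithium | [Li]c1c(-c2ccc(OCc3ccccc3)c(OC)c2)oc2c(OC)c(OCc3ccccc3)cc(OCc3ccccc3)c2c1=O
F3 | step 11 | 5,7-bis(benzyloxy)-2-(4-benzyloxy-3-methoxyphenyl)-8-methoxy-3-(4,4,5,5-tetramethyl-1,3,2-dioxaborolan-2-yl)chromen-4-one | CC1(C)OB(c2c(-c3ccc(OCc4ccccc4)c(OC)c3)oc3c(OC)c(OCc4ccccc4)cc(OCc4ccccc4)c3c2=O)OC1(C)C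
F4 | step 11 | 5,7-bis(benzyloxy)-2-(4-benzyloxy-3-methoxyphenyl)-3-hydroxy-8-methoxychromen-4-one | O=c1c(O)c(-c2ccc(OCc3ccccc3)c(OC)c2)oc2c(OC)c(OCc3ccccc3)cc(OCc3ccccc3)c12
F5 | step 13 | dipotassium 5-hydroxy-3,8-dimethoxy-2-(3-methoxy-4-oxidophenyl)-4-oxochromen-7-olate | [K+].[K+].COc1cc(-c2oc3c(OC)c([O-])cc(O)c3c(=O)c2OC)ccc1[O-]
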